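Late in the run the two earlier flasks have stopped moving, so that is where to read them.

common to all: Z 0.10 M; X 0.10 M
- grey: L 0.80 equiv; D 1.4 mol%; run made earlier
- teal: L 0.80 equiv; D 6.4 mol%; run made earlier
- larch: L 0.800 equiv; D 1 mol%; time 2.0 min
- alder: L 0.800 equiv; D 4 mol%; time 2.0 min

| run | time / s | J / % | Q / % |
|---|---|---|---|
| grey | 10.0 | 29.7 | 2.0 |
| grey | 15.0 | 31.8 | 3.5 |
| grey | 30.0 | 36.7 | 1.7 |
| grey | 40.0 | 36.8 | 3.5 |
| grey | 60.0 | 37.3 | 2.0 |
| teal | 12.0 | 35.6 | 1.3 |
| teal | 25.0 | 36.7 | 1.2 |
| teal | 40.0 | 39.3 | 1.9 |
| teal | 50.0 | 37.2 | 2.3 |
| teal | 60.0 | 38.0 | 0.7 |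

(standard deviation of a reading: 1 percentage point)

- D is single-handed; Z and X are mirror images of each other, charged as a racemate, each of them at the stated concentration
- the earlier runs were read with a standard deviation of 1 percentage point
- an excess is below zero if the other one leads

- the flask that ends with the higher excess of J over Q in the product, or "neither" when 2 percentage points or less lies between them (larch / alder / neither)
- excess of J over Q in the product at the end, larch
- excess of J over Q in the product at the end, alder

From 40.0 s on, the 5 readings of grey and teal average 37.7% J and 2.08% Q. Their sum, 39.8%, is about the 40.0% that L allows, so in grey and teal L reads as the limiting reagent. Yet D differs 4.57-fold between these runs. One D turns both Z and X, so if each rate is proportional to D, D cancels from the ratio of J to Q.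

What remains is the selectivity factor s: the logarithm of the fraction of Z left over the logarithm of the fraction of X left. Here s reads 33.0, resting on a small Q with a scatter of 1 percentage point per reading, and the excess reads 89.5%.

Now count turnovers. Larch needs 80.0 per D and alder 20.0, while grey shows 56.1 by 60.0 s. Larch's need is untested by these runs; if larch leaves L unused, more of its Z stays, and I expect its excess to come out slightly higher. My reckoning is both near 89.5%, so neither.

The forecast said alder, with 86% for larch and 91% for alder, from "a small unselective background".

The answer is neither: larch 90.4%, alder 90.1%. Larch ends with 2.7% of its L left and alder with 0%.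

    D → E (k = 0.0150 s⁻¹)
    L + D + X → D + Q (k = 45.0 L² mol⁻² s⁻¹)
    D → G (k = 1.30 × 10⁻⁴ s⁻¹)
    L + D + Z → D + J (k = 1600 L² mol⁻² s⁻¹)

Put to use on larch, s turns the 26% of Z left into 2.00% Q and an excess of 89.7%.

In a neighbour of larch with 0.200 equiv of L, little Z is consumed, so Z and X stay close, the ratio of J to Q stays near s and the excess near (s−1)/(s+1), which is 94.1%. That neighbour computes to 94.0%, ending with Z at 40.3% and X at 49.7%.

The data are simulated from invented constants.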